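**Retrosynthetic overview**

1. The target is reached by global acid deprotection of a MOM/TES-protected chalcone. Its C5–C(=O) bond is cut to an aryllithium at C5 (between the MOM ethers on C4 and C6) and the Weinreb amide of 4-(MOM-oxy)cinnamic acid.
2. The C(CH3)2OH group on C2 comes from a tert-butyl ester at C2 by two methyl additions.
3. The dihydrofuran ring is the only ring made (both benzene rings are bought). O1–C2 and C2–C3 are cut together: a [4+1] annulation of the o-quinone methide from a phloroglucinol Mannich phenol (gives O1, C7a, C3a, C3) with the ylide carbon of a C2-symmetric trans-2,5-dimethylthiolanium acetate (gives C2 and its ester).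
4. Feature used: C2 of the dihydrofuran bears one carbon substituent and is flanked only by O1 and the benzylic C3H2, so it can arrive as a single ylide carbon. The sole stereocentre (C2, S) is set in that step.
5. Building blocks: phloroglucinol, hexane-2,5-diol (C2-symmetric isomer), tert-butyl bromoacetate, 4-hydroxycinnamic acid.

Key step: step 6

Which betaine epimer closes faster cannot be derived with certainty. The sulfide enantiomer that leads to the (S)-ester is chosen by trial; the two enantiomeric sulfides are made identically, each from the corresponding hexane-2,5-diol.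

**Route**

Step 1
Reactants: 1 phloroglucinol
Product: 2 3,5-bis(methoxymethoxy)phenol
Conditions: MOMCl (2.0 equiv), i-Pr2NEt, CH2Cl2/THF, 0 °C to rt; chromatography
Reagents that add atoms: chloromethyl methyl ether, COCCl
Why: Base-mediated O-alkylation (Williamson-type) of the C3-symmetric triol, whose three hydroxyls are equivalent, so the bis-ether is one constitutional isomer that only has to be separated from the mono- and tris-ethers.

Step 2
Reactants: 2 3,5-bis(methoxymethoxy)phenol
Product: 3 2-[(dimethylamino)methyl]-3,5-bis(methoxymethoxy)phenol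
Conditions: Me2NH (40% aq, 1.05 equiv), CH2O (37% aq, 1.05 equiv), EtOH, 0 °C to rt
Reagents that add atoms: formaldehyde, C=O; dimethylamine, CNC
Why: Phenol Mannich reaction, in which the iminium ion is delivered by the hydrogen-bonded phenol to an ortho carbon; the two ortho carbons are equivalent, the para carbon is shielded by two MOM ethers, and one equivalent of reagent limits double aminomethylation.

Step 3
Reactants: 4 hexane-2,5-diol (C2-symmetric isomer)
Product: 5 hexane-2,5-diyl dimethanesulfonate (C2-symmetric isomer)
Conditions: MsCl, Et3N, CH2Cl2, −10 to 0 °C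
Reagents that add atoms: methanesulfonyl chloride, CS(=O)(=O)Cl
Why: Sulfonylation takes place at oxygen, so both stereocentres are left untouched.

Step 4
Reactants: 5 hexane-2,5-diyl dimethanesulfonate (C2-symmetric isomer)
Product: 6 trans-2,5-dimethylthiolane
Conditions: Na2S·9H2O, DMSO, rt; pentane extraction, distillation
Reagents that add atoms: sodium sulfide, [Na+].[Na+].[S-2]
Why: Double SN2 thioetherification, the second a 5-exo-tet closure, inverts both carbinol carbons and turns the C2-symmetric dimesylate into the trans-thiolane.

Step 5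
Reactants: 6 trans-2,5-dimethylthiolane; 7 tert-butyl bromoacetate
Product: 8 trans-1-(2-tert-butoxy-2-oxoethyl)-2,5-dimethylthiolan-1-ium bromide
Conditions: acetone (concentrated), rt, 48 h; trituration with Et2O
Reagents that add atoms: none
Why: SN2 S-alkylation of the sulfide by the reactive α-bromo ester; the C2 symmetry of the thiolane makes its two sulfur lone pairs equivalent, so a single sulfonium salt forms.

Step 6
Reactants: 3 2-[(dimethylamino)methyl]-3,5-bis(methoxymethoxy)phenol; 8 trans-1-(2-tert-butoxy-2-oxoethyl)-2,5-dimethylthiolan-1-ium bromide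
Product: 13 tert-butyl (2S)-4,6-bis(methoxymethoxy)-2,3-dihydro-1-benzofuran-2-carboxylate, via benzylammonium iodide 9 (not isolated), via o-quinone methide 10 (not isolated), via sulfonium ylide 11 (not isolated), via phenoxide betaine 12 (not isolated)
Conditions: MeI (1.05 equiv), MeCN, rt, then evaporate; 8 (1.3 equiv; enantiomer chosen for the (2S) product), Cs2CO3 (3 equiv), CH2Cl2, −30 to 0 °C
Reagents that add atoms: none
Why: Proposed new method: N-methylation converts the benzylic amine into a leaving group, and carbonate then both releases the phenoxide, which expels trimethylamine to give o-quinone methide 10, and deprotonates 8 to the ester-stabilised ylide 11; the ylide carbon attacks the exocyclic CH2 of 10 (new C2–C3 bond) with rearomatisation to phenoxide betaine 12, whose phenoxide then displaces the neutral thiolane from that same carbon (new O1–C2 bond). The closest known reaction type is the [4+1] annulation of o-quinone methides, released from 2-hydroxybenzyl ammonium salts or sulfones, with stabilised sulfonium, ammonium or pyridinium ylides, which is established for racemic 3-unsubstituted dihydrobenzofurans and in asymmetric form where C3 is also substituted, whereas steering a lone C2 centre with a chiral sulfide leaving group has not been shown. The dihydrofuran ring, the only ring formed in the route, closes by 5-exo-tet SN2 substitution with inversion at the sulfonium-bearing carbon. C2 is controlled by the C2-symmetric thiolanium unit: the C–H flanked by ester and sulfonium in 12 is acidic and can be relayed by the nearby phenoxide, so the two betaine epimers should equilibrate faster than they close, and the epimer in which neither ring methyl group blocks the in-line approach of the phenoxide, the (R)-betaine with the chosen sulfide enantiomer, should close faster and give (S)-13. The step also needs a single annulation mode and a product that holds its configuration: 3 has one unprotected hydroxyl with symmetry-equivalent ortho carbons, so only one quinone methide and one ring fusion can arise, and the tert-butyl ester together with the heterogeneous carbonate and sub-ambient temperature should keep the α-aryloxy ester centre from epimerising once the ring is closed.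

Step 7
Reactants: 13 tert-butyl (2S)-4,6-bis(methoxymethoxy)-2,3-dihydro-1-benzofuran-2-carboxylate
Product: 14 2-[(2S)-4,6-bis(methoxymethoxy)-2,3-dihydro-1-benzofuran-2-yl]propan-2-ol
Conditions: MeMgBr (4 equiv), THF, 0 °C to rt; aq NH4Cl
Reagents that add atoms: methylmagnesium bromide, C[Mg]Br
Why: Double Grignard addition to the ester via the methyl ketone; attack on the chelating α-aryloxy ester should outpace enolisation, so the C2 configuration is carried through and the MOM acetals are inert.

Step 8
Reactants: 14 2-[(2S)-4,6-bis(methoxymethoxy)-2,3-dihydro-1-benzofuran-2-yl]propan-2-ol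
Product: 15 triethyl({2-[(2S)-4,6-bis(methoxymethoxy)-2,3-dihydro-1-benzofuran-2-yl]propan-2-yl}oxy)silane
Conditions: TESCl, imidazole, DMAP (cat.), DMF, rt to 40 °C
Reagents that add atoms: chlorotriethylsilane, CC[Si](Cl)(CC)CC
Why: Silylation of the tertiary alcohol under nucleophilic catalysis removes the only acidic proton before metalation and, unlike silyl triflates, does not endanger the aryl MOM acetals.

Step 9
Reactants: 16 (E)-4-hydroxycinnamic acid
Product: 17 (E)-3-(4-hydroxyphenyl)-N-methoxy-N-methylprop-2-enamide
Conditions: MeNHOMe·HCl, EDC·HCl, HOBt (cat.), i-Pr2NEt, DMF, 0 °C to rt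
Reagents that add atoms: N,O-dimethylhydroxylamine hydrochloride, CNOC.Cl
Why: Carbodiimide-mediated amide coupling (Weinreb amide formation), in which the amine outcompetes the free phenol for the activated ester and the E-alkene is not touched.

Step 10
Reactants: 17 (E)-3-(4-hydroxyphenyl)-N-methoxy-N-methylprop-2-enamide
Product: 18 (E)-N-methoxy-3-[4-(methoxymethoxy)phenyl]-N-methylprop-2-enamide
Conditions: MOMCl, i-Pr2NEt, CH2Cl2, 0 °C to rt
Reagents that add atoms: chloromethyl methyl ether, COCCl
Why: O-alkylation of the phenol gives an acetal that tolerates the aryllithium and is removed together with the other MOM groups in the last step.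

Step 11
Reactants: 15 triethyl({2-[(2S)-4,6-bis(methoxymethoxy)-2,3-dihydro-1-benzofuran-2-yl]propan-2-yl}oxy)silane; 18 (E)-N-methoxy-3-[4-(methoxymethoxy)phenyl]-N-methylprop-2-enamide
Product: 20 (E)-1-[(2S)-4,6-bis(methoxymethoxy)-2-{2-[(triethylsilyl)oxy]propan-2-yl}-2,3-dihydro-1-benzofuran-5-yl]-3-[4-(methoxymethoxy)phenyl]prop-2-en-1-one, via C5 aryllithium 19 (not isolated)
Conditions: n-BuLi (1.15 equiv), THF, 0 °C, 1 h; then 18 (1.2 equiv), −78 to 0 °C; aq NH4Cl
Reagents that add atoms: none
Why: Directed ortho-metalation followed by Weinreb ketone synthesis: C5–H lies between the two cooperating MOM ethers and should be removed in preference to C7–H, which has one MOM neighbour and the weakly coordinating ring oxygen, and the aryllithium adds 1,2 to the amide to give a chelated tetrahedral adduct that releases the E-enone only on work-up.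

Step 12
Reactants: 20 the protected chalcone of step 11
Product: 21 (E)-1-[(2S)-4,6-dihydroxy-2-(2-hydroxypropan-2-yl)-2,3-dihydro-1-benzofuran-5-yl]-3-(4-hydroxyphenyl)prop-2-en-1-one (target)
Conditions: 3 M aq HCl/MeOH (1:10), rt, monitored; NaHCO3 quench
Reagents that add atoms: none
Why: Acid-catalysed methanolysis cleaves the three aryl MOM acetals and the silyl ether in one operation, and mild acid at room temperature should leave the tertiary alcohol (ionisation disfavoured by the adjacent ring oxygen), the E-enone and the C2 stereocentre untouched.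

**Compound list**

1 | phloroglucinol | Oc1cc(O)cc(O)c1 | starting material
2 | 3,5-bis(methoxymethoxy)phenol | COCOc1cc(O)cc(OCOC)c1 | intermediate
3 | 2-[(dimethylamino)methyl]-3,5-bis(methoxymethoxy)phenol | CN(C)Cc1c(O)cc(OCOC)cc1OCOC | intermediate
4 | hexane-2,5-diol (C2-symmetric isomer, as a single enantiomer; 4–6, 8, 11 and 12 drawn without their configuration) | CC(O)CCC(C)O | starting material
5 | hexane-2,5-diyl dimethanesulfonate (C2-symmetric isomer) | CC(OS(C)(=O)=O)CCC(C)OS(C)(=O)=O | intermediate
6 | trans-2,5-dimethylthiolane | CC1CCC(C)S1 | intermediate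
7 | tert-butyl bromoacetate | CC(C)(C)OC(=O)CBr | starting material
8 | trans-1-(2-tert-butoxy-2-oxoethyl)-2,5-dimethylthiolan-1-ium bromide | CC1CCC(C)[S+]1CC(=O)OC(C)(C)C.[Br-] | intermediate
9 | {[2-hydroxy-4,6-bis(methoxymethoxy)phenyl]methyl}trimethylammonium iodide (formed in the flask, not isolated) | C[N+](C)(C)Cc1c(O)cc(OCOC)cc1OCOC.[I-] | intermediate
10 | 3,5-bis(methoxymethoxy)-6-methylidenecyclohexa-2,4-dien-1-one, the o-quinone methide (not isolated) | C=C1C(=O)C=C(OCOC)C=C1OCOC | intermediate
11 | tert-butyl 2-(trans-2,5-dimethylthiolan-1-ium-1-yl)acetate ylide (not isolated) | CC1CCC(C)[S+]1[CH-]C(=O)OC(C)(C)C | intermediate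
12 | tert-butyl 2-(trans-2,5-dimethylthiolan-1-ium-1-yl)-3-[2-oxido-4,6-bis(methoxymethoxy)phenyl]propanoate, phenoxide betaine, epimers at C2 interconverting (not isolated) | CC1CCC(C)[S+]1C(Cc1c([O-])cc(OCOC)cc1OCOC)C(=O)OC(C)(C)C | intermediate
13 | tert-butyl (2S)-4,6-bis(methoxymethoxy)-2,3-dihydro-1-benzofuran-2-carboxylate | CC(C)(C)OC(=O)[C@@H]1Cc2c(cc(OCOC)cc2OCOC)O1 | intermediate
14 | 2-[(2S)-4,6-bis(methoxymethoxy)-2,3-dihydro-1-benzofuran-2-yl]propan-2-ol | CC(C)(O)[C@@H]1Cc2c(cc(OCOC)cc2OCOC)O1 | intermediate
15 | triethyl({2-[(2S)-4,6-bis(methoxymethoxy)-2,3-dihydro-1-benzofuran-2-yl]propan-2-yl}oxy)silane | CC[Si](CC)(CC)OC(C)(C)[C@@H]1Cc2c(cc(OCOC)cc2OCOC)O1 | intermediate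
16 | (E)-4-hydroxycinnamic acid | O=C(O)/C=C/c1ccc(O)cc1 | starting material
17 | (E)-3-(4-hydroxyphenyl)-N-methoxy-N-methylprop-2-enamide | CON(C)C(=O)/C=C/c1ccc(O)cc1 | intermediate
18 | (E)-N-methoxy-3-[4-(methoxymethoxy)phenyl]-N-methylprop-2-enamide | CON(C)C(=O)/C=C/c1ccc(OCOC)cc1 | intermediate
19 | C5-lithio derivative of 15, lithium between the two MOM ethers (not isolated) | CC[Si](CC)(CC)OC(C)(C)[C@@H]1Cc2c(cc(OCOC)c([Li])c2OCOC)O1 | intermediate
20 | (E)-1-[(2S)-4,6-bis(methoxymethoxy)-2-{2-[(triethylsilyl)oxy]propan-2-yl}-2,3-dihydro-1-benzofuran-5-yl]-3-[4-(methoxymethoxy)phenyl]prop-2-en-1-one | CC[Si](CC)(CC)OC(C)(C)[C@@H]1Cc2c(cc(OCOC)c(C(=O)/C=C/c3ccc(OCOC)cc3)c2OCOC)O1 | intermediate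
21 | (E)-1-[(2S)-4,6-dihydroxy-2-(2-hydroxypropan-2-yl)-2,3-dihydro-1-benzofuran-5-yl]-3-(4-hydroxyphenyl)prop-2-en-1-one | CC(C)(O)[C@@H]1Cc2c(cc(O)c(C(=O)/C=C/c3ccc(O)cc3)c2O)O1 | target

**Step count**

Total steps: 12. Longest linear sequence: 8 steps (3, 4, 5, 6, 7, 8, 11, 12, from diol 4).

**Steps most likely to fail**

1. Step 6 (proposed new method).
- What may go wrong: ring closure of the betaine may outrun interconversion of its epimers, or the two diastereomeric closures may differ too little in rate, so that enantioselectivity is poor. Self-condensation of the quinone methide may also lower the yield.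
- Fallback (known chemistry), setting out from 3 and returning at 14: 3 is quaternised with MeI as in step 6 and the salt 9 is treated with commercial ethyl (dimethylsulfuranylidene)acetate and K2CO3 in CH2Cl2 at rt. Quinone methide 10 is trapped by this achiral ylide to the dimethylsulfonium betaine F1, which closes with loss of dimethyl sulfide to racemic ethyl 4,6-bis(methoxymethoxy)-2,3-dihydro-1-benzofuran-2-carboxylate F2. This is the established racemic form of the annulation and needs no stereocontrol. Preparative chiral-phase chromatography then separates ethyl (2S)-4,6-bis(methoxymethoxy)-2,3-dihydro-1-benzofuran-2-carboxylate F3 from ethyl (2R)-4,6-bis(methoxymethoxy)-2,3-dihydro-1-benzofuran-2-carboxylate F4. The latter can be racemised with NaOEt/EtOH and resubmitted, and the configuration is to be assigned by ECD or X-ray of a derivative. F3 with MeMgBr (THF, 0 °C) gives 14.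

2. Step 11.
- What may go wrong: 1,2-addition of the doubly ortho-substituted aryllithium to the Weinreb amide may be slow, so that base-induced breakdown of the N-methoxy amide or conjugate addition competes. Site selectivity of the deprotonation should be checked by a D2O quench.
- Fallback, setting out from 18 and 15 and returning at 20: 18 is reduced with DIBAL-H (THF, −78 °C) to (E)-3-[4-(methoxymethoxy)phenyl]prop-2-enal F5. Aryllithium 19, generated from 15 as in step 11, adds 1,2 to this far more electrophilic aldehyde at −78 °C. This gives (E)-1-[(2S)-4,6-bis(methoxymethoxy)-2-{2-[(triethylsilyl)oxy]propan-2-yl}-2,3-dihydro-1-benzofuran-5-yl]-3-[4-(methoxymethoxy)phenyl]prop-2-en-1-ol F6 as a mixture of carbinol epimers. MnO2 (CH2Cl2, rt) oxidises this benzylic, allylic alcohol to 20.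

3. Step 12.
- What may go wrong: while the acetals are being cleaved, a liberated ortho-phenol may add to the enone under acid catalysis (chalcone-to-flavanone isomerisation).
- Fallback, setting out from 20 and returning at 21: instead of stopping the acid treatment early, 20 is held in HCl/MeOH until all four protecting groups are gone, accepting ring closure. This gives the linear flavanone (2S)-4-hydroxy-2-(2-hydroxypropan-2-yl)-7-(4-hydroxyphenyl)-2,3,6,7-tetrahydro-5H-furo[3,2-g]chromen-5-one F7 (closure through the C6 oxygen) and the angular flavanone (8S)-5-hydroxy-8-(2-hydroxypropan-2-yl)-2-(4-hydroxyphenyl)-2,3,8,9-tetrahydro-4H-furo[2,3-h]chromen-4-one F8 (closure through the C4 oxygen), each as a mixture of epimers at the new aryl-bearing carbon. The crude mixture is dissolved in degassed aqueous KOH/MeOH at rt, where retro-oxa-Michael opening converts all flavanone isomers into the same chalcone polyphenolate. Cold acidification (dilute HCl, 0 °C) with immediate extraction gives 21.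

**Further compounds**

F1 | step 6 | ethyl 2-(dimethylsulfonio)-3-[2-oxido-4,6-bis(methoxymethoxy)phenyl]propanoate (betaine, not isolated) | C[S+](C)C(Cc1c([O-])cc(OCOC)cc1OCOC)C(=O)OCC
F2 | step 6 | racemic ethyl 4,6-bis(methoxymethoxy)-2,3-dihydro-1-benzofuran-2-carboxylate | CCOC(=O)C1Cc2c(cc(OCOC)cc2OCOC)O1
F3 | step 6 | ethyl (2S)-4,6-bis(methoxymethoxy)-2,3-dihydro-1-benzofuran-2-carboxylate | CCOC(=O)[C@@H]1Cc2c(cc(OCOC)cc2OCOC)O1
F4 | step 6 | ethyl (2R)-4,6-bis(methoxymethoxy)-2,3-dihydro-1-benzofuran-2-carboxylate | CCOC(=O)[C@H]1Cc2c(cc(OCOC)cc2OCOC)O1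
F5 | step 11 | (E)-3-[4-(methoxymethoxy)phenyl]prop-2-enal | COCOc1ccc(/C=C/C=O)cc1
F6 | step 11 | (E)-1-[(2S)-4,6-bis(methoxymethoxy)-2-{2-[(triethylsilyl)oxy]propan-2-yl}-2,3-dihydro-1-benzofuran-5-yl]-3-[4-(methoxymethoxy)phenyl]prop-2-en-1-ol (carbinol epimers) | CC[Si](CC)(CC)OC(C)(C)[C@@H]1Cc2c(cc(OCOC)c(C(O)/C=C/c3ccc(OCOC)cc3)c2OCOC)O1
F7 | step 12 | (2S)-4-hydroxy-2-(2-hydroxypropan-2-yl)-7-(4-hydroxyphenyl)-2,3,6,7-tetrahydro-5H-furo[3,2-g]chromen-5-one (C7 epimers) | CC(C)(O)[C@@H]1Cc2c(O1)cc1OC(c3ccc(O)cc3)CC(=O)c1c2O
F8 | step 12 | (8S)-5-hydroxy-8-(2-hydroxypropan-2-yl)-2-(4-hydroxyphenyl)-2,3,8,9-tetrahydro-4H-furo[2,3-h]chromen-4-one (C2 epimers) | CC(C)(O)[C@@H]1Cc2c(O1)cc(O)c1C(=O)CC(c3ccc(O)cc3)Oc21
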